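The earlier runs and the new flask were computed for an exercise; scatter was added.

4 questions stood on this flask, and I wanted them answered before I chose the next run.

in all of them: first end groups 0.75 M; third end groups 0.375 M
- autumn: second end groups 0.75 M; temperature −20 °C; the very flask that is asked about, followed so far
- winter: second end groups 0.75 M; temperature −25 °C; run made earlier
- flask: second end groups 0.750 M; temperature −20 °C; time 4.0 h

| run | time / min | links / % |
|---|---|---|
| autumn | 30.0 | 27.7 |
| autumn | 60.0 | 21.5 |
| autumn | 90.0 | 20.1 |
| autumn | 150 | 20.6 |
| autumn | 180 | 20.3 |
| autumn | 240 | 20.7 |
| winter | 30.0 | 36.6 |
| winter | 60.0 | 27.0 |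
| winter | 90.0 | 21.3 |
| winter | 150 | 14.1 |
| winter | 180 | 12.6 |
| winter | 240 | 11.1 |

(scatter of a reading: 1 percentage point)

- eta: at 4.0 h take out 90% of the links then present, then wait 8.0 h
- theta: change nothing and wait 8.0 h more
- beta: at 4.0 h add second end groups, 100% of the amount charged, then wait 8.0 h
- gamma: at 4.0 h raise the temperature by 25 K, then wait 8.0 h

- removed links is counted in
- additions bring no volume worth counting

* links, in percent of the first end groups first charged, at 4.0 h
* the remedy with the largest gain of links, or "none" below 2 percentage points (eta / theta / beta / gamma / none)
* links present, with what was taken out counted in, in percent of the first end groups first charged, after eta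
* links present, with what was taken out counted in, in percent of the first end groups first charged, after beta

1. I decided to count turnovers, a turnover being one relaxation half-life. In the autumn run I took the differences between successive links readings, 6.2 percentage points and then 1.4 points, because differences over equal steps need no assumed resting level. Their ratio gave the relaxation half-life, the time in which links close half of their distance to where they rest: 14.0 min. The second difference stands against a scatter of 1 point, so this is a rough reading.

2. The winter run, treated the same way, gave 39.9 min. That is longer than in the autumn run by a factor of 2.85.

3. Every option waits 8.0 h, which is 34.3 turnovers of the autumn flask. So I ranked the options by where links rest, not by speed.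

4. The last 3 autumn readings average 20.5%, which was my estimate for the flask at 4.0 h. The last winter reading is lower, 11.1%, so the resting level looked temperature-dependent, as under thermodynamic control. I therefore put gamma on the next run and left theta out, since it adds turnovers to a flat curve. I reckoned no values for eta or beta.

5. The forecast gave 20.4% (19.7% to 21.1%) for now, 31.5% (27% to 37%) after eta and 32% (26% to 40%) after beta. It chose gamma, saying “relaxation is fast, so gamma is best”.

6. The flask gave 19.6% at 4.0 h, 30.6% after eta and 20.5% after beta, and the best remedy was gamma, with a gain of 31 points.

    first end groups + second end groups → links (k = 0.0170 /M/s, Ea = 37.0 kJ/mol)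
    second end groups + third end groups → links of the second sort (k = 0.0530 /M/s, Ea = 39.0 kJ/mol)
    links ⇌ isomer of the product (K = 1.70, k = 4.60 × 10⁻⁴ /s, Ea = 76.0 kJ/mol, ΔH = −90.0 kJ/mol)
    2 first end groups → homo dimer (k = 0.00170 /M/s, Ea = 42.0 kJ/mol)
    (constants at −20 °C)

Links in the flask read 19.7% at 120 min and 19.5% at 2400 min, a span of roughly 163 turnovers as counted with the rough half-life I had read from the autumn run, 14.0 min. In the flask at 240 min, isomer of the product stood to links as 1.70 to one. The repeat at −45 °C held 47.7% links beside 6.17% isomer of the product at 240 min, a ratio of 0.129 to one.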